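**Strategy.** The target is a (2S,4R)-luteoliflavan bonded through C4 to C8 of (−)-epigallocatechin gallate. The route exploits the ortho carbon pair C8a/C4a of ring A of the upper flavan, next to the C5 oxygen: this ring is inserted as 3,5-bis(benzyloxy)benzyne between O1 and C4. The alkoxide of an (S)-3-aryl-3-hydroxy-N,N-dimethylpropanamide adds to the aryne terminus remote from the C5 oxygen (future C8a); the aryl anion at C4a then closes ring C onto the amide carbon (future C4). One operation thus makes O1–C8a and C4a–C4 and leaves C2 untouched. Reduction, capture of the C4 cation by C8 of perbenzylated EGCG trans to the C2 aryl group, and hydrogenolysis complete the route.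

Key step: step 6

Remark on the chemistry: flavonoid numbering is used (O1, C2–C4, C4a–C8a, primed positions for ring B). Compounds 1, 9, 10, 19 and 21 are taken as commercially available. Benzyl is the only permanent protecting group.

**Step 1**
Reactants: 1 3,5-bis(benzyloxy)phenol
Product: 2 3,5-bis(benzyloxy)phenyl N-isopropylcarbamate
Conditions: iPrNCO, Et3N (cat.), CH2Cl2, rt
Reagents that add atoms: isopropyl isocyanate CC(C)N=C=O
Why: Carbamoylation of a phenol by addition to an isocyanate installs the ortho-directing group, which step 3 removes under mild base.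

**Step 2**
Reactants: 2 3,5-bis(benzyloxy)phenyl N-isopropylcarbamate
Product: 6 3,5-bis(benzyloxy)-2-(trimethylsilyl)phenyl N-isopropylcarbamate, via N-silylated carbamate 3 (not isolated), via ortho-lithiated carbamate 4 (not isolated), via doubly silylated carbamate 5 (not isolated)
Conditions: TBSOTf, TMEDA, Et2O, 0 °C → rt; n-BuLi (2.2 equiv), TMEDA, −78 °C; TMSCl, −78 °C → rt; sat. aq. NaHSO4
Reagents that add atoms: chlorotrimethylsilane C[Si](C)(C)Cl
Why: Directed ortho-metalation of the in situ N-silylated O-aryl carbamate should lithiate the position between the carbamate and a benzyloxy group (the two ortho positions are equivalent), −78 °C should spare the benzyl ethers from rearrangement, and the acidic work-up removes the N-silyl group.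

**Step 3**
Reactants: 6 3,5-bis(benzyloxy)-2-(trimethylsilyl)phenyl N-isopropylcarbamate
Product: 8 3,5-bis(benzyloxy)-2-(trimethylsilyl)phenyl trifluoromethanesulfonate, via silylphenol 7 (not isolated)
Conditions: DBU, Et2NH, MeCN, 40 °C; then PhNTf2, rt
Reagents that add atoms: N-phenylbis(trifluoromethanesulfonimide) O=S(=O)(N(c1ccccc1)S(=O)(=O)C(F)(F)F)C(F)(F)F
Why: E1cB cleavage of the N–H carbamate (the isocyanate is trapped by Et2NH as a urea) frees the phenoxide, which is triflated in the same flask to give the o-silylaryl triflate aryne precursor without acid that could protodesilylate the electron-rich arylsilane.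

**Step 4**
Reactants: 9 methyl 3,4-bis(benzyloxy)benzoate; 10 N,N-dimethylacetamide
Product: 12 3-[3,4-bis(benzyloxy)phenyl]-N,N-dimethyl-3-oxopropanamide, via lithium enolate 11 (not isolated)
Conditions: LiN(iPr)2 (2.2 equiv), 10 (2.2 equiv), THF, −78 → 0 °C; sat. aq. NH4Cl
Reagents that add atoms: none
Why: Crossed Claisen condensation of an amide enolate with a non-enolisable aryl ester, driven by deprotonation of the β-keto amide formed.

**Step 5**
Reactants: 12 3-[3,4-bis(benzyloxy)phenyl]-N,N-dimethyl-3-oxopropanamide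
Product: 13 (3S)-3-[3,4-bis(benzyloxy)phenyl]-3-hydroxy-N,N-dimethylpropanamide
Conditions: RuCl(p-cymene)[(S,S)-TsDPEN] (1 mol %), HCO2H/Et3N (5:2), DMF, 40 °C
Reagents that add atoms: none
Why: Noyori asymmetric transfer hydrogenation of the aryl ketone, in which the (S,S) ligand should deliver hydride in the same sense as for acetophenone and so set the S carbinol (the future C2), while benzyl ethers and the amide are inert to this homogeneous catalyst.

**Step 6**
Reactants: 13 (3S)-3-[3,4-bis(benzyloxy)phenyl]-3-hydroxy-N,N-dimethylpropanamide; 8 3,5-bis(benzyloxy)-2-(trimethylsilyl)phenyl trifluoromethanesulfonate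
Product: 17 (2S)-5,7-bis(benzyloxy)-2-[3,4-bis(benzyloxy)phenyl]chroman-4-one, via sodium alkoxide 14 (not isolated), via aryne 15 (not isolated), via hemiaminal alkoxide 16 (not isolated)
Conditions: NaH (1.05 equiv), THF, 0 °C; then KF, 18-crown-6, slow addition of 8 (1.3 equiv), THF, 0 °C → rt; sat. aq. NH4Cl
Reagents that add atoms: none
Why: Proposed new method: fluoride unmasks 3,5-bis(benzyloxy)benzyne 15 from 8, the pre-formed alkoxide 14 adds to the aryne terminus remote from the neighbouring benzyloxy group (future C8a), and the aryl anion thus placed at the future C4a, stabilised inductively by the flanking C5 oxygen, attacks the tethered dimethylamide carbonyl (future C4) before any proton source can quench it. The closest known reaction types are the tandem aryne coupling–cyclisation of salicylates and o-hydroxyaryl ketones (xanthone and xanthene annulations) and the aryne insertion into amide C–N bonds, in which aryne-derived aryl anions are acylated intramolecularly; an aliphatic β-hydroxy amide has not been shown as the four-atom partner. Ring C (O1–C2–C3–C4–C4a–C8a) closes in the 6-exo-trig mode at the amide carbonyl. No lasting stereocentre is created: C2 keeps its S configuration because its C–O bond is never broken, and the C4 hemiaminal centre of 16 disappears on work-up. The step needs O-attack at C8a, which the distortion of the 3-alkoxyaryne should secure, and acylation instead of protonation, which the aprotic sodium alkoxide should secure; adduct 16 does not expel dimethylamide, so the base-sensitive flavanone (retro-oxa-Michael opening to the chalcone would racemise C2) is released only in the NH4Cl work-up.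

**Step 7**
Reactants: 17 (2S)-5,7-bis(benzyloxy)-2-[3,4-bis(benzyloxy)phenyl]chroman-4-one
Product: 18 (2S,4S)-5,7-bis(benzyloxy)-2-[3,4-bis(benzyloxy)phenyl]chroman-4-ol
Conditions: NaBH4, THF/MeOH, 0 °C → rt; aq. NaHCO3 work-up
Reagents that add atoms: none
Why: Borohydride reduction of the aryl ketone with axial hydride delivery should give mainly the 2,4-cis alcohol, whose C4 configuration is of no consequence because step 10 ionises it, and the neutral work-up protects this acid-labile benzylic alcohol.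

**Step 8**
Reactants: 19 (−)-epigallocatechin
Product: 20 5,7,3',4',5'-penta-O-benzyl-(−)-epigallocatechin
Conditions: BnBr (5.5 equiv), K2CO3 (6 equiv), DMF, 0 °C → rt, argon
Reagents that add atoms: benzyl bromide BrCc1ccccc1
Why: Williamson etherification of the five phenols with a carbonate base, which is too weak to deprotonate the secondary 3-OH, should leave that alcohol free and both stereocentres untouched, and benzylating before the gallate is attached keeps that ester away from base.

**Step 9**
Reactants: 20 5,7,3',4',5'-penta-O-benzyl-(−)-epigallocatechin; 21 3,4,5-tris(benzyloxy)benzoic acid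
Product: 23 octa-O-benzyl-EGCG, via O-acylisourea 22 (not isolated)
Conditions: 21 (1.5 equiv), DCC, DMAP (0.3 equiv), CH2Cl2, 0 °C → rt
Reagents that add atoms: none
Why: Steglich esterification, in which DMAP relays the acyl group from the O-acylisourea to the hindered axial 3-OH, forms the gallate ester with retention at C3 because the C3–O bond is never broken.

**Step 10**
Reactants: 18 (2S,4S)-5,7-bis(benzyloxy)-2-[3,4-bis(benzyloxy)phenyl]chroman-4-ol; 23 octa-O-benzyl-EGCG
Product: 24 (2S,4R)-5,7,3',4'-tetra-O-benzyl-luteoliflavan-(4→8)-octa-O-benzyl-EGCG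
Conditions: TMSOTf (0.3 equiv), 23 (3 equiv), 4 Å MS, CH2Cl2, −78 → −40 °C; Et3N quench
Reagents that add atoms: none
Why: TMSOTf ionises the benzylic 4-OH to a flavan-4-yl cation stabilised by O1 and the 5,7-benzyloxy groups, which alkylates C8 of 23 in a Friedel–Crafts reaction (C8 has one flanking benzyloxy group, C6 has two); axial attack on the half-chair cation anti to the equatorial C2 aryl group should set the 2,4-trans (4R) centre, and the excess of 23 should outcompete self-condensation of 18.

**Step 11**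
Reactants: 24 (2S,4R)-5,7,3',4'-tetra-O-benzyl-luteoliflavan-(4→8)-octa-O-benzyl-EGCG
Product: 25 (2S,4R)-5,7,3',4'-tetrahydroxyflavan-(4→8)-(−)-epigallocatechin 3-O-gallate (CNP0190017.1)
Conditions: H2 (1 atm), Pd(OH)2/C, THF/MeOH/H2O (degassed), rt
Reagents that add atoms: none
Why: Hydrogenolysis of the twelve benzyl ethers under neutral conditions should leave the gallate ester, the interflavan bond, the cyclic benzylic ethers and all four stereocentres untouched.

**Compound list**

1 | 3,5-bis(benzyloxy)phenol | Oc1cc(OCc2ccccc2)cc(OCc2ccccc2)c1 | starting material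
2 | 3,5-bis(benzyloxy)phenyl N-isopropylcarbamate | CC(C)NC(=O)Oc1cc(OCc2ccccc2)cc(OCc2ccccc2)c1 | intermediate
3 | 3,5-bis(benzyloxy)phenyl N-(tert-butyldimethylsilyl)-N-isopropylcarbamate | CC(C)N([Si](C)(C)C(C)(C)C)C(=O)Oc1cc(OCc2ccccc2)cc(OCc2ccccc2)c1 | intermediate (not isolated)
4 | 2-lithio derivative of 3 (lithium between the carbamate oxygen and a benzyloxy group) | CC(C)N([Si](C)(C)C(C)(C)C)C(=O)Oc1cc(OCc2ccccc2)cc(OCc2ccccc2)c1[Li] | intermediate (not isolated)
5 | 3,5-bis(benzyloxy)-2-(trimethylsilyl)phenyl N-(tert-butyldimethylsilyl)-N-isopropylcarbamate | CC(C)N([Si](C)(C)C(C)(C)C)C(=O)Oc1cc(OCc2ccccc2)cc(OCc2ccccc2)c1[Si](C)(C)C | intermediate (not isolated)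
6 | 3,5-bis(benzyloxy)-2-(trimethylsilyl)phenyl N-isopropylcarbamate | CC(C)NC(=O)Oc1cc(OCc2ccccc2)cc(OCc2ccccc2)c1[Si](C)(C)C | intermediate
7 | 3,5-bis(benzyloxy)-2-(trimethylsilyl)phenol | Oc1cc(OCc2ccccc2)cc(OCc2ccccc2)c1[Si](C)(C)C | intermediate (not isolated)
8 | 3,5-bis(benzyloxy)-2-(trimethylsilyl)phenyl trifluoromethanesulfonate | O=S(=O)(Oc1cc(OCc2ccccc2)cc(OCc2ccccc2)c1[Si](C)(C)C)C(F)(F)F | intermediate
9 | methyl 3,4-bis(benzyloxy)benzoate | COC(=O)c1ccc(OCc2ccccc2)c(OCc2ccccc2)c1 | starting material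
10 | N,N-dimethylacetamide | CC(=O)N(C)C | starting material
11 | lithium enolate of N,N-dimethylacetamide | C=C(O[Li])N(C)C | intermediate (not isolated)
12 | 3-[3,4-bis(benzyloxy)phenyl]-N,N-dimethyl-3-oxopropanamide | CN(C)C(=O)CC(=O)c1ccc(OCc2ccccc2)c(OCc2ccccc2)c1 | intermediate
13 | (3S)-3-[3,4-bis(benzyloxy)phenyl]-3-hydroxy-N,N-dimethylpropanamide | CN(C)C(=O)C[C@@H](c1ccc(OCc2ccccc2)c(OCc2ccccc2)c1)O | intermediate
14 | sodium alkoxide of 13 | CN(C)C(=O)C[C@@H](c1ccc(OCc2ccccc2)c(OCc2ccccc2)c1)[O-].[Na+] | intermediate (not isolated)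
15 | 3,5-bis(benzyloxy)benzyne | C1#CC(OCc2ccccc2)=CC(OCc2ccccc2)=C1 | intermediate (not isolated)
16 | sodium (2S)-5,7-bis(benzyloxy)-2-[3,4-bis(benzyloxy)phenyl]-4-(dimethylamino)chroman-4-olate (C4 epimers) | CN(C)C1([O-])C[C@@H](c2ccc(OCc3ccccc3)c(OCc3ccccc3)c2)Oc2cc(OCc3ccccc3)cc(OCc3ccccc3)c21.[Na+] | intermediate (not isolated)
17 | (2S)-5,7-bis(benzyloxy)-2-[3,4-bis(benzyloxy)phenyl]chroman-4-one | O=C1C[C@@H](c2ccc(OCc3ccccc3)c(OCc3ccccc3)c2)Oc2cc(OCc3ccccc3)cc(OCc3ccccc3)c21 | intermediate
18 | (2S,4S)-5,7-bis(benzyloxy)-2-[3,4-bis(benzyloxy)phenyl]chroman-4-ol (2,4-cis) | O[C@H]1C[C@@H](c2ccc(OCc3ccccc3)c(OCc3ccccc3)c2)Oc2cc(OCc3ccccc3)cc(OCc3ccccc3)c21 | intermediate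
19 | (−)-epigallocatechin (2R,3R) | O[C@@H]1Cc2c(O)cc(O)cc2O[C@@H]1c1cc(O)c(O)c(O)c1 | starting material
20 | 5,7,3',4',5'-penta-O-benzyl-(−)-epigallocatechin, (2R,3R)-5,7-bis(benzyloxy)-2-[3,4,5-tris(benzyloxy)phenyl]chroman-3-ol | O[C@@H]1Cc2c(OCc3ccccc3)cc(OCc3ccccc3)cc2O[C@@H]1c1cc(OCc2ccccc2)c(OCc2ccccc2)c(OCc2ccccc2)c1 | intermediate
21 | 3,4,5-tris(benzyloxy)benzoic acid | O=C(O)c1cc(OCc2ccccc2)c(OCc2ccccc2)c(OCc2ccccc2)c1 | starting material
22 | O-acylisourea from 21 and DCC, N,N'-dicyclohexylcarbamimidic 3,4,5-tris(benzyloxy)benzoic anhydride | O=C(OC(=NC1CCCCC1)NC1CCCCC1)c1cc(OCc2ccccc2)c(OCc2ccccc2)c(OCc2ccccc2)c1 | intermediate (not isolated)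
23 | octa-O-benzyl-EGCG (2R,3R) | O=C(O[C@@H]1Cc2c(OCc3ccccc3)cc(OCc3ccccc3)cc2O[C@@H]1c1cc(OCc2ccccc2)c(OCc2ccccc2)c(OCc2ccccc2)c1)c1cc(OCc2ccccc2)c(OCc2ccccc2)c(OCc2ccccc2)c1 | intermediate
24 | (2S,4R)-5,7,3',4'-tetra-O-benzyl-luteoliflavan-(4→8)-octa-O-benzyl-EGCG (2,4-trans) | O=C(O[C@@H]1Cc2c(OCc3ccccc3)cc(OCc3ccccc3)c([C@@H]3C[C@@H](c4ccc(OCc5ccccc5)c(OCc5ccccc5)c4)Oc4cc(OCc5ccccc5)cc(OCc5ccccc5)c43)c2O[C@@H]1c1cc(OCc2ccccc2)c(OCc2ccccc2)c(OCc2ccccc2)c1)c1cc(OCc2ccccc2)c(OCc2ccccc2)c(OCc2ccccc2)c1 | intermediate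
25 | (2S,4R)-5,7,3',4'-tetrahydroxyflavan-(4→8)-(−)-epigallocatechin 3-O-gallate (CNP0190017.1) | O=C(O[C@@H]1Cc2c(O)cc(O)c([C@@H]3C[C@@H](c4ccc(O)c(O)c4)Oc4cc(O)cc(O)c43)c2O[C@@H]1c1cc(O)c(O)c(O)c1)c1cc(O)c(O)c(O)c1 | target

**Step count.** Total: 11 steps. Longest linear sequence: 7 steps (1, 2, 3, 6, 7, 10, 11).

**Steps most likely to fail**

1. Step 6 (proposed new method). The aryl anion may be protonated before it reaches the amide, the alkoxide may undergo retro-aldol cleavage or attack the sulfur of the triflate, or C2 may lose its configuration. The fallback sets out from 13 and 8 and comes back at 17; it makes the two bonds one after the other by known reactions. Fluoride-induced O-arylation of alcohol 13 by the aryne from 8 with protic quench (CsF, MeCN, rt; the C2–O bond is not broken) should give (3S)-3-[3,5-bis(benzyloxy)phenoxy]-3-[3,4-bis(benzyloxy)phenyl]-N,N-dimethylpropanamide F1. Activation of the amide with Tf2O and 2-fluoropyridine (CH2Cl2, −78 → 0 °C) and intramolecular Vilsmeier–Haack-type acylation of the phloroglucinol ring, at the position between the ether oxygen and a benzyloxy group, should give the cyclic iminium triflate F2. Aqueous NaHCO3 hydrolyses F2 to flavanone 17.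

2. Step 10. The flavan-4-yl cation may be captured by ring A of a second molecule of 18 (oligomerisation), facial selectivity at C4 may be poor, or attack may occur at C6 of 23. The fallback sets out from 18 and comes back at 25; it blocks ring A of the electrophile temporarily. NBS (2.1 equiv, CH2Cl2, −78 → −20 °C) should brominate C6 and C8 of 18 to give (2S,4S)-6,8-dibromo-5,7-bis(benzyloxy)-2-[3,4-bis(benzyloxy)phenyl]chroman-4-ol F3, whose ring A can no longer act as a nucleophile. Coupling of F3 with 23 (TMSOTf, CH2Cl2, −78 → −40 °C) should give the 6,8-dibromo derivative of 24 F4. H2, Pd(OH)2/C and Et3N in THF/MeOH then remove both bromine atoms together with the twelve benzyl groups and give 25.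

3. Step 8. Fivefold benzylation under base may be accompanied by epimerisation at C2 of the catechin, C-benzylation of ring A or autoxidation of the pyrogallol ring. The fallback sets out from 18 and comes back at 25; it dispenses with the protected lower unit (compounds 20 and 23). It uses purchased, unprotected (−)-epigallocatechin 3-O-gallate, the 3-O-gallate of 19, as the nucleophile. Acid-catalysed condensation of 18 with this free polyphenol (5 equiv; HCl cat., dioxane/EtOH, rt) should give 5,7,3',4'-tetra-O-benzyl-luteoliflavan-(4→8)-EGCG F5 with the 2,4-trans arrangement of 25, since the free phloroglucinol ring is a far better nucleophile than ring A of 18. Hydrogenolysis (H2, Pd(OH)2/C, THF/MeOH) then gives 25.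

**Further compounds**

F1 | step 6 | (3S)-3-[3,5-bis(benzyloxy)phenoxy]-3-[3,4-bis(benzyloxy)phenyl]-N,N-dimethylpropanamide | CN(C)C(=O)C[C@@H](c1ccc(OCc2ccccc2)c(OCc2ccccc2)c1)Oc1cc(OCc2ccccc2)cc(OCc2ccccc2)c1
F2 | step 6 | (2S)-5,7-bis(benzyloxy)-2-[3,4-bis(benzyloxy)phenyl]chroman-4-ylidene-dimethyliminium triflate | C[N+](C)=C1C[C@@H](c2ccc(OCc3ccccc3)c(OCc3ccccc3)c2)Oc2cc(OCc3ccccc3)cc(OCc3ccccc3)c21.[O-]S(=O)(=O)C(F)(F)F
F3 | step 10 | (2S,4S)-6,8-dibromo-5,7-bis(benzyloxy)-2-[3,4-bis(benzyloxy)phenyl]chroman-4-ol | O[C@H]1C[C@@H](c2ccc(OCc3ccccc3)c(OCc3ccccc3)c2)Oc2c(Br)c(OCc3ccccc3)c(Br)c(OCc3ccccc3)c21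
F4 | step 10 | 6,8-dibromo derivative of 24 (bromine on ring A of the upper unit, spatial arrangement as in 24) | O=C(O[C@@H]1Cc2c(OCc3ccccc3)cc(OCc3ccccc3)c([C@@H]3C[C@@H](c4ccc(OCc5ccccc5)c(OCc5ccccc5)c4)Oc4c(Br)c(OCc5ccccc5)c(Br)c(OCc5ccccc5)c43)c2O[C@@H]1c1cc(OCc2ccccc2)c(OCc2ccccc2)c(OCc2ccccc2)c1)c1cc(OCc2ccccc2)c(OCc2ccccc2)c(OCc2ccccc2)c1
F5 | step 8 | 5,7,3',4'-tetra-O-benzyl-luteoliflavan-(4→8)-EGCG (2,4-trans, spatial arrangement as in 25, lower unit unprotected) | O=C(O[C@@H]1Cc2c(O)cc(O)c([C@@H]3C[C@@H](c4ccc(OCc5ccccc5)c(OCc5ccccc5)c4)Oc4cc(OCc5ccccc5)cc(OCc5ccccc5)c43)c2O[C@@H]1c1cc(O)c(O)c(O)c1)c1cc(O)c(O)c(O)c1
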